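**Retrosynthetic overview** (chain atoms numbered C5, the CH2 on the furan, to C19, the lactone carbonyl)
- The strategy rests on the intact isoprene unit C6–C7=C8(CH3)–C9, which sits between the furylmethyl carbon C5 and the C10 carbinol; C10 is five bonds from C15 and six from C16 of the γ-lactone ring, so it must be set by a reagent, not by the substrate.
- Last disconnection: C9–C10 and C5–C6 are cut together, giving the C10–C19 enal lactone, isoprene and a furan-3-ylmethylzinc reagent, to be joined by a nickel-catalysed three-component coupling under chiral phosphoramidite control; zinc carries one furylmethyl group and one (trimethylsilyl)methyl group as a non-transferred spectator.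
- Enal lactone: from (2E,6E)-farnesol via its acetate; the terminal isopropylidene is cleaved to the C19 acid, Shi epoxidation of C15=C16 and anti 5-exo lactonisation set C15 (R) and C16 (S), then acetate exchange and allylic oxidation.
- Rings: the γ-lactone is the only ring made (step 6); the furan is bought as furan-3-ylmethanol and carried into the zinc reagent; the key step closes no ring.

Key step: step 12

Assumption: the sense of induction of the phosphoramidite in the nickel step cannot be derived from precedent; the (S)-binaphthyl ligand is written, and its antipode would be used if a trial coupling on 3-methylbut-2-enal showed the opposite sense at the carbinol carbon.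

**Route**

Step 1
Reactants: 1 (2E,6E)-farnesol
Product: 2 (2E,6E)-farnesyl acetate
Conditions: Ac2O, pyridine, 4-(dimethylamino)pyridine (cat.), CH2Cl2, 0 °C to rt
Reagents that add atoms: acetic anhydride, CC(=O)OC(C)=O
Why: DMAP-catalysed O-acetylation of the primary allylic alcohol, the ester later deactivating the adjacent C11=C12 alkene towards electrophilic oxidants.

Step 2
Reactants: 2 (2E,6E)-farnesyl acetate
Product: 3 (2E,6E)-10-bromo-11-hydroxy-3,7,11-trimethyldodeca-2,6-dien-1-yl acetate (racemic at the CHBr carbon)
Conditions: N-bromosuccinimide, THF/H2O, 0 °C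
Reagents that add atoms: N-bromosuccinimide, O=C1CCC(=O)N1Br; water, O
Why: Terminal-selective bromohydrin formation, in which electrophilic bromine in aqueous THF attacks the exposed isopropylidene alkene in preference to the internal and the acetate-deactivated alkenes and water opens the bromonium ion at the tertiary carbon; the racemic centre is destroyed in step 4.

Step 3
Reactants: 3 bromohydrin acetate
Product: 4 (2E,6E)-9-(3,3-dimethyloxiran-2-yl)-3,7-dimethylnona-2,6-dien-1-yl acetate (racemic)
Conditions: 1,8-diazabicyclo[5.4.0]undec-7-ene (DBU), toluene, rt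
Reagents that add atoms: none
Why: Intramolecular Williamson closure (3-exo-tet) of the tertiary hydroxyl onto the secondary bromide, with an amidine base that does not transesterify the acetate.

Step 4
Reactants: 4 terminal epoxide
Product: 5 (2E,6E)-3,7-dimethyl-10-oxodeca-2,6-dien-1-yl acetate
Conditions: H5IO6, THF/Et2O, 0 °C
Reagents that add atoms: none
Why: Periodic acid hydrates the trisubstituted epoxide and cleaves the resulting glycol (Malaprade cleavage) to the C19 aldehyde and acetone, without touching the two trisubstituted alkenes or the acetate.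

Step 5
Reactants: 5 C19 aldehyde
Product: 6 (4E,8E)-10-acetoxy-4,8-dimethyldeca-4,8-dienoic acid
Conditions: NaClO2, NaH2PO4, 2-methylbut-2-ene, t-BuOH/H2O, rt
Reagents that add atoms: sodium chlorite, [Na+].[O-]Cl=O
Why: Pinnick oxidation of the aldehyde to the acid, with 2-methylbut-2-ene removing HOCl so that the alkenes are not chlorinated.

Step 6
Reactants: 6 dienoic acid
Product: 8 (2E,6R)-6-hydroxy-3-methyl-6-[(2S)-2-methyl-5-oxooxolan-2-yl]hex-2-en-1-yl acetate, via epoxy acid 7 (not isolated)
Conditions: 1,2:4,5-di-O-isopropylidene-β-D-erythro-2,3-hexodiulo-2,6-pyranose (0.3 equiv), KHSO5 (as Oxone, 2KHSO5·KHSO4·K2SO4), K2CO3, Bu4NHSO4, aq. Na2B4O7 buffer, MeCN/dimethoxymethane, 0 °C; then acidify to pH 4, extract; camphor-10-sulfonic acid (cat.), CH2Cl2, rt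
Reagents that add atoms: potassium peroxymonosulfate, [K+].[O-]S(=O)(=O)OO
Why: Shi asymmetric epoxidation, in which the dioxirane of the D-fructose-derived ketone attacks the electron-rich C15=C16 alkene (C11=C12 is deactivated by the allylic acetate) through the spiro transition state that gives the (15R,16R)-epoxide 7, after which acid drives 5-exo opening by the carboxyl group at the tertiary carbon with inversion, so that C15 (R) comes from the epoxidation and C16 (S) from the anti opening.

Step 7
Reactants: 8 hydroxy lactone acetate
Product: 9 (5S)-5-[(1R,4E)-1,6-dihydroxy-4-methylhex-4-en-1-yl]-5-methyloxolan-2-one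
Conditions: K2CO3 (0.3 equiv), MeOH, 0 °C; AcOH quench; pyridinium p-toluenesulfonate (cat.), CH2Cl2, rt
Reagents that add atoms: none
Why: Base-catalysed methanolysis (Zemplén-type transesterification) removes the unhindered primary allylic acetate, and the brief acid treatment re-closes any γ-lactone opened by methoxide, the γ,γ-disubstituted lactone being the favoured form; no stereocentre is touched.

Step 8
Reactants: 9 diol lactone
Product: 10 (2E,6R)-6-hydroxy-3-methyl-6-[(2S)-2-methyl-5-oxooxolan-2-yl]hex-2-enal
Conditions: activated MnO2 (excess), CH2Cl2, rt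
Reagents that add atoms: none
Why: MnO2 oxidises only the allylic primary alcohol, giving the (E)-enal, and leaves the saturated secondary C15 alcohol untouched.

Step 9
Reactants: 10 hydroxy enal
Product: 11 (2E,6R)-6-acetoxy-3-methyl-6-[(2S)-2-methyl-5-oxooxolan-2-yl]hex-2-enal
Conditions: Ac2O, pyridine, 4-(dimethylamino)pyridine (cat.), CH2Cl2, 0 °C to rt
Reagents that add atoms: acetic anhydride, CC(=O)OC(C)=O
Why: DMAP-catalysed acetylation of the hindered secondary C15 alcohol under mild basic conditions that the β,β-disubstituted enal and the lactone tolerate.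

Step 10
Reactants: 12 furan-3-ylmethanol
Product: 13 3-(chloromethyl)furan
Conditions: SOCl2, pyridine, Et2O, 0 °C
Reagents that add atoms: thionyl chloride, ClS(Cl)=O
Why: Chlorodehydroxylation through the chlorosulfite ester, with pyridine taking up HCl so that the acid-sensitive furan survives.

Step 11
Reactants: 13 3-(chloromethyl)furan
Product: 15 (furan-3-ylmethyl)[(trimethylsilyl)methyl]zinc, via (furan-3-ylmethyl)zinc chloride 14 (not isolated)
Conditions: Zn dust (1.5 equiv, activated with 1,2-dibromoethane and Me3SiCl), LiCl (1.5 equiv), THF, 0 °C to rt; decant from excess Zn; Me3SiCH2Li (1.0 equiv, pentane), −30 °C to 0 °C; solvent exchange to toluene, filtration under argon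
Reagents that add atoms: zinc, [Zn]; (trimethylsilyl)methyllithium, [Li]C[Si](C)(C)C
Why: LiCl-promoted direct zinc insertion into the heterobenzylic chloride gives the benzylic-type zinc chloride 14 with little Wurtz coupling, and salt metathesis (transmetalation) with Me3SiCH2Li converts it into the mixed diorganozinc, in which the (trimethylsilyl)methyl group is a non-transferable ligand, so that the one furylmethyl group on zinc is the group delivered in step 12.

Step 12
Reactants: 11 acetoxy enal lactone; 15 (furan-3-ylmethyl)[(trimethylsilyl)methyl]zinc; 16 isoprene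
Product: 18 15-acetylirciformonin B, (1R,4E,6S,8E)-11-(furan-3-yl)-6-hydroxy-4,8-dimethyl-1-[(2S)-2-methyl-5-oxooxolan-2-yl]undeca-4,8-dien-1-yl acetate, via zinc alkoxide 17 (not isolated)
Conditions: Ni(acac)2 (10 mol %), (S)-1,1'-binaphthalene-2,2'-diyl N,N-bis[(R)-1-phenylethyl]phosphoramidite (12 mol %), isoprene (5 equiv), THF, 0 °C to rt, 15 (1.5–2 equiv, toluene solution) added by syringe pump; pH 7 phosphate buffer
Reagents that add atoms: none
Why: Proposed new method: reduction of Ni(acac)2 by 15 should give a zerovalent nickel–phosphoramidite complex on which isoprene and the zinc-coordinated aldehyde of 11 cyclise oxidatively, forming C9–C10 at the diene CH2 attached to the methyl-substituted carbon and leaving an η3-allylnickel alkoxide over C6–C8; zinc then takes the alkoxide and passes its furylmethyl group to nickel, the bulky (trimethylsilyl)methyl group staying on zinc, and reductive elimination at the unsubstituted terminus C6 forms C5–C6 and the zinc alkoxide 17, which buffer converts into 18. The closest known reaction type is the Ni(acac)2-catalysed three-component coupling of 1,3-dienes, aldehydes and Me2Zn or Ph2Zn to (E)-homoallylic alcohols, together with nickel–phosphoramidite-catalysed enantioselective reductive couplings of dienes with aldehydes; neither transfer of a heterobenzylic group from a mixed diorganozinc nor an enantioselective alkylative version is established. No ring is closed. The one new stereocentre, C10 (S), is set in the carbon–carbon bond-forming oxidative cyclisation by the chiral ligand alone, since C15 and C16 are too remote to bias either aldehyde face. The step needs attack at C9 and not C6, 1,4- over 1,2-coupling and E geometry, which should follow from the greater nucleophilicity of the methyl-substituted diene terminus and from a syn η3-allyl intermediate whose C9 arm is tied to nickel through oxygen and which couples at its less hindered end; it also needs the catalysed path to outrun direct addition of the benzylic-type zinc reagent to the aldehyde, which slow addition of a salt-poor solution of 15 into excess isoprene is meant to secure. Conjugate addition is blocked by the two β-substituents of the enal, neither the lactone nor the acetate reacts with a diorganozinc, and a furylmethyl group on nickel cannot undergo β-hydride elimination.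

**Compound list**

1 | (2E,6E)-farnesol | CC(C)=CCC/C(C)=C/CC/C(C)=C/CO | starting material
2 | (2E,6E)-farnesyl acetate | CC(C)=CCC/C(C)=C/CC/C(C)=C/COC(C)=O | intermediate
3 | (2E,6E)-10-bromo-11-hydroxy-3,7,11-trimethyldodeca-2,6-dien-1-yl acetate (racemic at CHBr) | CC(C)(O)C(Br)CC/C(C)=C/CC/C(C)=C/COC(C)=O | intermediate
4 | (2E,6E)-9-(3,3-dimethyloxiran-2-yl)-3,7-dimethylnona-2,6-dien-1-yl acetate (racemic) | CC1(C)OC1CC/C(C)=C/CC/C(C)=C/COC(C)=O | intermediate
5 | (2E,6E)-3,7-dimethyl-10-oxodeca-2,6-dien-1-yl acetate | O=CCC/C(C)=C/CC/C(C)=C/COC(C)=O | intermediate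
6 | (4E,8E)-10-acetoxy-4,8-dimethyldeca-4,8-dienoic acid | OC(=O)CC/C(C)=C/CC/C(C)=C/COC(C)=O | intermediate
7 | 3-[(2R,3R)-3-[(3E)-5-acetoxy-3-methylpent-3-en-1-yl]-2-methyloxiran-2-yl]propanoic acid | CC(=O)OC/C=C(C)/CC[C@H]1O[C@]1(C)CCC(=O)O | intermediate
8 | (2E,6R)-6-hydroxy-3-methyl-6-[(2S)-2-methyl-5-oxooxolan-2-yl]hex-2-en-1-yl acetate | CC(=O)OC/C=C(C)/CC[C@@H](O)[C@]1(C)CCC(=O)O1 | intermediate
9 | (5S)-5-[(1R,4E)-1,6-dihydroxy-4-methylhex-4-en-1-yl]-5-methyloxolan-2-one | OC/C=C(C)/CC[C@@H](O)[C@]1(C)CCC(=O)O1 | intermediate
10 | (2E,6R)-6-hydroxy-3-methyl-6-[(2S)-2-methyl-5-oxooxolan-2-yl]hex-2-enal | O=C/C=C(C)/CC[C@@H](O)[C@]1(C)CCC(=O)O1 | intermediate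
11 | (2E,6R)-6-acetoxy-3-methyl-6-[(2S)-2-methyl-5-oxooxolan-2-yl]hex-2-enal | CC(=O)O[C@H](CC/C(C)=C/C=O)[C@]1(C)CCC(=O)O1 | intermediate
12 | furan-3-ylmethanol | OCc1ccoc1 | starting material
13 | 3-(chloromethyl)furan | ClCc1ccoc1 | intermediate
14 | (furan-3-ylmethyl)zinc chloride | Cl[Zn]Cc1ccoc1 | intermediate
15 | (furan-3-ylmethyl)[(trimethylsilyl)methyl]zinc | C[Si](C)(C)C[Zn]Cc1ccoc1 | intermediate
16 | isoprene | C=CC(C)=C | starting material
17 | [(trimethylsilyl)methyl]zinc C10-alkoxide of the target | CC(=O)O[C@H](CC/C(C)=C/[C@@H](O[Zn]C[Si](C)(C)C)C/C(C)=C/CCc1ccoc1)[C@]1(C)CCC(=O)O1 | intermediate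
18 | 15-acetylirciformonin B | CC(=O)O[C@H](CC/C(C)=C/[C@@H](O)C/C(C)=C/CCc1ccoc1)[C@]1(C)CCC(=O)O1 | target

**Count and risks**

Total step count: 12 (nine to the enal lactone, two to the zinc reagent, one coupling). Longest linear sequence: 10 steps (steps 1–9 and 12).

Steps most likely to fail:

1. Step 12 (proposed new method). What may go wrong: uncatalysed 1,2-addition of the furylmethylzinc reagent to the aldehyde outrunning the nickel cycle, coupling at the wrong allyl terminus or with Z geometry, competing transfer of the (trimethylsilyl)methyl group, suppression of the three-component path by the phosphoramidite, or weak facial control at C10. Fallback by known chemistry, setting out from 11 and returning at 18: asymmetric propargylation of 11 with allenylboronic acid pinacol ester under a chiral phosphoric acid (3,3'-bis(2,4,6-triisopropylphenyl)-1,1'-binaphthyl-2,2'-diyl hydrogen phosphate, antipode chosen for 10S) should give (1R,4E,6S)-6-hydroxy-4-methyl-1-[(2S)-2-methyl-5-oxooxolan-2-yl]non-4-en-8-yn-1-yl acetate F1. Zirconium-catalysed methylalumination of the terminal alkyne (Me3Al, Cp2ZrCl2, water-accelerated, CH2Cl2, −30 °C, the carbinol carried as its aluminium alkoxide) followed by iodinolysis should give (1R,4E,6S,8E)-6-hydroxy-9-iodo-4,8-dimethyl-1-[(2S)-2-methyl-5-oxooxolan-2-yl]nona-4,8-dien-1-yl acetate F2, the C7=C8 geometry being fixed by syn addition. Separately, commercial 2-(furan-3-yl)ethanol is converted (I2, PPh3, imidazole) into 3-(2-iodoethyl)furan F3, and zinc insertion (Zn dust, LiCl, THF) gives [2-(furan-3-yl)ethyl]zinc iodide F4. Negishi coupling of F2 with F4 (Pd(PPh3)4, THF, rt) forms C6–C7 and should give 18.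

2. Step 6. What may go wrong: competing epoxidation of the acetate-bearing alkene, partial acetate hydrolysis at the pH of the epoxidation, poor partitioning of the carboxylate between the phases, or loss of clean inversion at C16 if the tertiary centre ionises or the C11=C12 alkene takes part before the carboxyl group attacks. Fallback, setting out from 6 and returning at 8: the two events are separated and run on a neutral substrate. Esterification (Me3SiCHN2, MeOH/toluene) gives methyl (4E,8E)-10-acetoxy-4,8-dimethyldeca-4,8-dienoate F5. Shi epoxidation under the usual conditions for lipophilic alkenes gives methyl 3-[(2R,3R)-3-[(3E)-5-acetoxy-3-methylpent-3-en-1-yl]-2-methyloxiran-2-yl]propanoate F6, which can be freed from any regioisomeric epoxide by chromatography. Camphor-10-sulfonic acid in wet CH2Cl2 then closes the lactone through the ester carbonyl, with inversion at C16 and loss of methanol, to give 8.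

3. Step 11. What may go wrong: Wurtz-type homocoupling or incomplete conversion during zinc insertion, decomposition of the labile heterobenzylic chloride before it reaches the metal, or lithium salts carried through the filtration, which would speed the background carbonyl addition in step 12. Fallback, setting out from 13 and returning at 14: metal insertion is replaced by transmetalation from a purifiable stannane. Displacement of chloride in 13 with Bu3SnLi (from Bu3SnH and lithium diisopropylamide, THF, −78 °C) gives tributyl(furan-3-ylmethyl)stannane F7, which can be purified by chromatography. Tin–lithium exchange (n-BuLi, THF, −78 °C) gives (furan-3-ylmethyl)lithium F8, and ZnCl2 (1.0 equiv) converts it into 14, which is treated with Me3SiCH2Li as in step 11 to give 15.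

**Further compounds**

F1 | step 12 | (1R,4E,6S)-6-hydroxy-4-methyl-1-[(2S)-2-methyl-5-oxooxolan-2-yl]non-4-en-8-yn-1-yl acetate | CC(=O)O[C@H](CC/C(C)=C/[C@@H](O)CC#C)[C@]1(C)CCC(=O)O1
F2 | step 12 | (1R,4E,6S,8E)-6-hydroxy-9-iodo-4,8-dimethyl-1-[(2S)-2-methyl-5-oxooxolan-2-yl]nona-4,8-dien-1-yl acetate | CC(=O)O[C@H](CC/C(C)=C/[C@@H](O)C/C(C)=C/I)[C@]1(C)CCC(=O)O1
F3 | step 12 | 3-(2-iodoethyl)furan | ICCc1ccoc1
F4 | step 12 | [2-(furan-3-yl)ethyl]zinc iodide | I[Zn]CCc1ccoc1
F5 | step 6 | methyl (4E,8E)-10-acetoxy-4,8-dimethyldeca-4,8-dienoate | COC(=O)CC/C(C)=C/CC/C(C)=C/COC(C)=O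
F6 | step 6 | methyl 3-[(2R,3R)-3-[(3E)-5-acetoxy-3-methylpent-3-en-1-yl]-2-methyloxiran-2-yl]propanoate | CC(=O)OC/C=C(C)/CC[C@H]1O[C@]1(C)CCC(=O)OC
F7 | step 11 | tributyl(furan-3-ylmethyl)stannane | CCCC[Sn](CCCC)(CCCC)Cc1ccoc1
F8 | step 11 | (furan-3-ylmethyl)lithium | [Li]Cc1ccoc1
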